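## Analysis of the target

The target (32) is a trans-fused decalin of the eremophilane type. In eremophilane numbering, ring A is C1–C5 plus C10 and ring B is C5–C10; C3 carries the angelate, C4 the methyl C15, the quaternary C5 the angular methyl C14, C7 the isopropenyl group (C11–C13), C8 is the ketone, C9 carries the (E)-3-methylpent-2-enoate and C10 the ring-fusion hydrogen.

There are six stereocentres (C3, C4, C5, C7, C9, C10). The two methyls are cis (4β,5β), the C3 oxygen is α and trans to C15, H10 is α and trans to C14, and the C7 and C9 substituents are both α. In the chair–chair form every substituent except the axial C14 is equatorial, so C7, C9 and C10 are the thermodynamically preferred epimers, whereas C3, C4 and C5 have to be constructed.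

The sensitive points are:
- C7–H lies between the ketone and the isopropenyl group, so base or acid can move the alkene into conjugation (isopropylidene ketone).
- C9 is an α-acyloxy ketone (epimerisation, acyl shift).
- The angelate isomerises easily to the tiglate.
- Two different unsaturated esters sit on two secondary hydroxyls that must be told apart.

The hard part is the quaternary C5, wedged between the C4 stereocentre and the ring fusion, within the contiguous run C3–C4–C5–C10–C9, plus a C7 centre with no neighbouring stereocentre to relay control.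

The strategy rests on one feature: C5 is para to the C8 carbonyl. With the C7 and C9 substituents removed, ring B is a 4-methylcyclohexa-2,5-dienone in which C6 and C10 are mirror-related. Bonding C1 to one of them closes ring A and turns the prochiral C5 into the quaternary stereocentre.

## Retrosynthetic reasoning

**32 ⇒ 31 (C11=C12).** The β,γ-unsaturated ketone is the most fragile part of 32, so it is revealed last. The alkene is traced to the tertiary alcohol 31; no skeletal bond is cut. The tertiary hydroxyl is inert to every acylation before it and can be eliminated under neutral conditions at the end.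

**31 ⇒ 28 + 29; 28 ⇒ 27; 27 ⇒ 25 + 26 (ester C–O bonds).** The two esters are removed in the order that lets the hydroxyls be distinguished. The C3 angelate comes from alcohol 28 and acid 29. Alcohol 28 comes from silyl ether 27. The C9 ester of 27 comes from ketol 25 and acid 26. In 25 the C9 hydroxyl is the only acylable one: C3 is silylated and C11 is tertiary. The forward acylations must not isomerise the angelate or disturb the α-acyloxy ketone.

**25 ⇒ 23 ⇒ 21 (C9–O and C10–H).** The C9 oxygen is traced to oxidation of the C8–C9 silyl enol ether 23, and 23 to dissolving-metal reduction of the C9=C10 enone 21. One reduction therefore has to do two things: protonate C10 trans to the angular methyl, and deliver the enolate regiospecifically on the C9 side for oxygenation.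

**21 ⇒ 18 + 19 (C7–C11).** The three-carbon unit is attached by aldol addition of the α′-enolate of enone 18 to acetone (19). It is done at the enone stage for two reasons. C7 is then the only kinetically enolisable position. And the pseudo-axial C14 methyl shields the β face, so the side chain enters α (equatorial). On the cis-fused intermediate 16 the two folded conformers would expose opposite faces of C7, so the bond is not made there.

**18 ⇒ 17 ⇒ 16 (unsaturation pattern).** Enone 18 comes from trienone 17 by saturating the two disubstituted double bonds. Trienone 17 comes from the cyclisation product 16 by dehydrogenation. Because C7 of 16 is already sp2, unsaturation can only enter as C9=C10. The C10 centre of 16 is sacrificial; C5 is the stereocentre that matters.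

**16 ⇒ 15 (C1–C10, the key disconnection).** Cutting C1–C10 opens ring A and returns the symmetric dienone 15 with a Z-alkenyl iodide tether. The forward reaction must choose one of two diastereotopic enone arms, form the six-membered ring and end by C–H formation at C9. It gives the cis ring fusion, which is why C10 is reset later.

**15 ⇒ 14 ⇒ 10 + 11 (ring B).** The dienone comes from cyclohexenone 14 by dehydrogenation. Cyclohexenone 14 comes from a Robinson-type annulation of the α-branched aldehyde 10 with enone 11: a Michael bond from the aldehyde α-carbon, then an aldol condensation onto the aldehyde carbon. The quaternary carbon needs no stereocontrol because it becomes symmetric in 15.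

**10 ⇒ 9 ⇒ 8 (one-carbon homologation).** The α-methyl aldehyde is the hydrolysis product of enol ether 9, made from methyl ketone 8 by methoxymethylenation. The ketone carbon is the future C5 and its methyl is C14.

**8 ⇒ 7 ⇒ 6 ⇒ 5 ⇒ 2 + 3 (C3–C4).** The only two stereocentres that must be built from scratch, C4 and C3, are set together by an auxiliary-controlled syn-aldol between imide 3 and enal 2. The aldol 5 is converted through amide 6 and silyl ether 7 into ketone 8. The Z-iodoalkene comes in with the aldehyde, so no alkyne-to-iodoalkene conversion is needed beside the dienone.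

**2 ⇒ 1.** The labile enal 2 is made immediately before use from the stable ester 1.

## Alternatives that were turned down

**Alternative 1: aldehyde-initiated cationic bicyclisation.**
- Disconnection: C9–C10 and C4–C5 are cut together, leading back to an open-chain aldehyde with a C5=C10 alkene and a C3 silyl enol ether.
- Forward key step: Me2AlCl activates the C9 aldehyde, C10 of the alkene attacks it, and the C5 cation is captured by C4 of the enol ether. The product would be A1, the 9α-hydroxy-8β-(4-methoxybenzyloxy)-4β,5β-dimethyl-trans-decalin-3-one without the C7 substituent.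
- For: one operation closes both rings, forms two C–C bonds and up to four stereocentres, and gives the trans fusion directly. The C9 hydroxyl and a C8 oxygen are already there, so no C10 correction and no C9 hydroxylation are needed. On these points it is stronger than the chosen route.
- Against:
  - The C4–C5 bond joins a tertiary cation to a substituted enol ether carbon; proton loss or ene-type termination compete.
  - Alkene and enol ether geometry must both be pure to encode C4, C5 and C10.
  - All absolute control hangs on one α-alkoxy stereocentre (C8) in a flexible chain, and that centre is later destroyed by oxidation to the ketone.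
  - C3 arrives as a ketone to be reduced, and C7 still needs its side chain by the same late chemistry as here.
- Comparison: the chosen route takes its absolute stereochemistry from a catalyst acting on a rigid, symmetric dienone, supported by a reliable aldol. It pays for this with a longer redox sequence after the key step.

**Alternative 2: Ferrier carbocyclisation.**
- Disconnection: C6–C7 is cut and ring B is traced to a pyranoid ring in which the ring oxygen stands where C7 will be.
- Forward key step: Hg(OCOCF3)2 in aqueous acetone opens the enol-ether acetal, and the C7 enolate equivalent of the C8 ketone adds to the unmasked C6 aldehyde. The product would be A2, the 6-hydroxy-8-oxo decalin that already carries the C9 ester and the C3 silyl ether.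
- For: the C8 ketone/C9 ester pair arrives complete, with C9 fixed beforehand, under mild and dependable conditions. This is stronger than the chosen route, which needs a dissolving-metal step and an enol ether oxidation for the same pattern.
- Against:
  - The key step makes one C–C bond and one stereocentre (the C6 carbinol) that is not in the target and costs a deoxygenation.
  - C5, C4, C3, C10 and C9 must all be in place before it, so the difficult quaternary centre is pushed into a long precursor synthesis.
  - Mercury is used in quantity.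
  - The β-hydroxy ketone can eliminate, and C7 still has to be substituted.
- Comparison: the chosen key step itself creates the quaternary centre and a ring, which is where this target is hard.

**Alternative 3: quinone-ketal cycloadduct and siloxy-Cope rearrangement.**
- Disconnection: C4–C5 is cut in a [3,3] sense, tracing the decalin to a bridged bicyclic precursor.
- Forward key step: on heating, C4 of the E silyl enol ether bonds to C5 while the C2–C7 bridge bond breaks. The product would be A3, the cis-fused 9,9-dimethoxy-4β,5β-dimethyl-3-silyloxy-2,6-dien-8-one.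
- For: a very short assembly; the vicinal C4/C5 centres are set in one concerted, geometry-controlled event; C9 arrives oxidised; the C6=C7 enone is left as a handle; no transition metal is needed. In step count to the bicyclic core it beats the chosen route.
- Against:
  - The bridged precursor is racemic unless an auxiliary or resolution is added.
  - The cis fusion cannot be corrected while C9 is a ketal.
  - Unmasking C9 gives a 1,2-dione whose C9 carbonyl must then be reduced regio- and stereoselectively next to C8.
  - C3 arrives at the ketone level and needs reduction.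
- Comparison: the chosen route offers catalytic control of absolute configuration and a clean, regiodefined entry to the 9α-oxygen and the trans fusion from one enolate.

Key step: step 10

Assumption: (2E)-3-methylpent-2-enoic acid (26) is bought as the single E isomer; 10, 13 and 14 are carried as epimer mixtures at the carbon that becomes the symmetric C5 of 15.

## Route

Step 1
Reactants: 1 ethyl (2Z)-3-iodoprop-2-enoate
Product: 2 (2Z)-3-iodoprop-2-enal
Conditions: i-Bu2AlH, CH2Cl2, −78 °C; cold work-up, used at once
Reagents that add atoms: none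
Why: Partial hydride reduction of the ester stops at the aluminium hemiacetal at −78 °C and gives the aldehyde on cold work-up; the Z-iodoalkene is untouched and 2 is used directly because it isomerises on standing.

Step 2
Reactants: 2 (2Z)-3-iodoprop-2-enal; 3 (4S)-4-benzyl-3-propanoyl-1,3-oxazolidin-2-one
Product: 5 (4S)-4-benzyl-3-[(2S,3S,4Z)-3-hydroxy-5-iodo-2-methylpent-4-enoyl]-1,3-oxazolidin-2-one, via dibutylboron Z-enolate 4 (not isolated)
Conditions: 3, n-Bu2BOTf, i-Pr2NEt, CH2Cl2, 0 °C; then 2, −78 → 0 °C; pH 7 buffer, MeOH, H2O2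
Reagents that add atoms: none
Why: Evans syn-aldol: the Z-boron enolate 4 reacts through a closed Zimmerman–Traxler chair with the auxiliary carbonyl turned away, so the aldehyde adds opposite the benzyl group and C4 (2S) and C3 (3S) are set together in the syn relationship that becomes 4β-methyl/3α-oxygen; boron enolates add 1,2 to enals.

Step 3
Reactants: 5 (4S)-4-benzyl-3-[(2S,3S,4Z)-3-hydroxy-5-iodo-2-methylpent-4-enoyl]-1,3-oxazolidin-2-one
Product: 6 (2S,3S,4Z)-3-hydroxy-5-iodo-N-methoxy-N,2-dimethylpent-4-enamide
Conditions: MeNHOMe·HCl, AlMe3, CH2Cl2, −10 °C → rt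
Reagents that add atoms: N,O-dimethylhydroxylamine hydrochloride, CNOC.Cl
Why: Aluminium amide transamination to the Weinreb amide is assisted by the free β-hydroxyl through an aluminium chelate, releases the auxiliary and leaves the α-stereocentre untouched.

Step 4
Reactants: 6 (2S,3S,4Z)-3-hydroxy-5-iodo-N-methoxy-N,2-dimethylpent-4-enamide
Product: 7 (2S,3S,4Z)-3-[(tert-butyldimethylsilyl)oxy]-5-iodo-N-methoxy-N,2-dimethylpent-4-enamide
Conditions: t-BuMe2SiOTf, 2,6-lutidine, CH2Cl2, −78 → 0 °C
Reagents that add atoms: tert-butyldimethylsilyl triflate, CC(C)(C)[Si](C)(C)OS(=O)(=O)C(F)(F)F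
Why: Silylation of the secondary allylic alcohol with a silyl triflate and a hindered pyridine base; no stereocentre is formed or put at risk.

Step 5
Reactants: 7 (2S,3S,4Z)-3-[(tert-butyldimethylsilyl)oxy]-5-iodo-N-methoxy-N,2-dimethylpent-4-enamide
Product: 8 (3S,4S,5Z)-4-[(tert-butyldimethylsilyl)oxy]-6-iodo-3-methylhex-5-en-2-one
Conditions: MeMgBr, THF, −20 → 0 °C; aq. NH4Cl
Reagents that add atoms: methylmagnesium bromide, C[Mg]Br
Why: Weinreb ketone synthesis: the magnesium chelate of the tetrahedral adduct prevents over-addition and gives the methyl ketone (future C5 and C14) on work-up; at low temperature the α-centre and the alkenyl iodide are preserved.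

Step 6
Reactants: 8 (3S,4S,5Z)-4-[(tert-butyldimethylsilyl)oxy]-6-iodo-3-methylhex-5-en-2-one
Product: 9 (3R,4S,5Z)-4-[(tert-butyldimethylsilyl)oxy]-6-iodo-1-methoxy-2,3-dimethylhexa-1,5-diene (1E/1Z mixture)
Conditions: MeOCH2PPh3Cl, KN(SiMe3)2, THF, 0 °C; then 8, −78 °C → rt
Reagents that add atoms: (methoxymethyl)triphenylphosphonium chloride, COC[P+](c1ccccc1)(c1ccccc1)c1ccccc1.[Cl-]
Why: Wittig methoxymethylenation extends the ketone by one carbon as its enol ether; the base is kept in slight deficit relative to the salt to limit enolisation at C4, and the enol ether geometry is irrelevant.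

Step 7
Reactants: 9 (3R,4S,5Z)-4-[(tert-butyldimethylsilyl)oxy]-6-iodo-1-methoxy-2,3-dimethylhexa-1,5-diene (1E/1Z mixture)
Product: 10 (3R,4S,5Z)-4-[(tert-butyldimethylsilyl)oxy]-6-iodo-2,3-dimethylhex-5-enal (both C2 epimers)
Conditions: 1 M aq. HCl, THF, 0 °C → rt, stopped at full conversion
Reagents that add atoms: water, O
Why: Acid hydrolysis of the enol ether (C-protonation, hemiacetal collapse) should unmask the α-methyl aldehyde faster than the secondary silyl ether is cleaved; the new α-centre is left as a mixture because it becomes the symmetric C5.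

Step 8
Reactants: 10 (3R,4S,5Z)-4-[(tert-butyldimethylsilyl)oxy]-6-iodo-2,3-dimethylhex-5-enal (both C2 epimers); 11 but-3-en-2-one
Product: 14 4-methyl-4-[(2R,3S,4Z)-3-[(tert-butyldimethylsilyl)oxy]-5-iodopent-4-en-2-yl]cyclohex-2-en-1-one (both C4 epimers), via pyrrolidine enamine 12 (not isolated), via keto aldehyde 13 (not isolated)
Conditions: pyrrolidine, PhMe, 4 Å MS, rt; then 11, rt → 45 °C; then AcOH, NaOAc, H2O, 70 °C
Reagents that add atoms: pyrrolidine, C1CCNC1 (its atoms are held only in intermediate 12 and leave again before 14)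
Why: Stork enamine Robinson annulation: enamine 12 of the α-branched aldehyde adds to 11 at its only nucleophilic carbon and so builds the quaternary carbon, buffered hydrolysis gives 13, and intramolecular aldol condensation closes the 4,4-disubstituted cyclohexenone; C4 and C3 of the side chain are not enolisable in this sequence.

Step 9
Reactants: 14 4-methyl-4-[(2R,3S,4Z)-3-[(tert-butyldimethylsilyl)oxy]-5-iodopent-4-en-2-yl]cyclohex-2-en-1-one (both C4 epimers)
Product: 15 4-methyl-4-[(2R,3S,4Z)-3-[(tert-butyldimethylsilyl)oxy]-5-iodopent-4-en-2-yl]cyclohexa-2,5-dien-1-one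
Conditions: 2-iodoxybenzoic acid (IBX), PhMe/DMSO (2:1), 70 °C
Reagents that add atoms: none
Why: IBX dehydrogenation through the enol converts the enone into the cross-conjugated dienone, which merges both epimers of 14 into one compound with two equivalent ring arms; silyl ether and alkenyl iodide are inert to IBX.

Step 10
Reactants: 15 4-methyl-4-[(2R,3S,4Z)-3-[(tert-butyldimethylsilyl)oxy]-5-iodopent-4-en-2-yl]cyclohexa-2,5-dien-1-one
Product: 16 (4aS,5R,6R,8aS)-6-[(tert-butyldimethylsilyl)oxy]-4a,5-dimethyl-4a,5,6,8a-tetrahydronaphthalen-2(1H)-one (cis-fused; 3α-silyloxy-4β,5β-dimethyl-10β-H-1,6-dien-8-one in target numbering)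
Conditions: Pd(OAc)2 (10 mol %), BINAP (15 mol %; single enantiomer, chosen for the C5 configuration drawn in 16), HCO2Na, DMF, 60 °C, degassed
Reagents that add atoms: none
Why: Pd(OAc)2 is reduced in situ to a zerovalent palladium–BINAP complex, which inserts into the C1–I bond of 15 with retention of the Z geometry. The alkenylpalladium then adds syn across one of the two enone double bonds, C1 bonding to C10 and palladium to C9, in a 6-exo-trig migratory insertion that closes ring A (C1–C2–C3–C4–C5–C10). Because the tether is anchored at C5, C1 can reach C10 only from the face that carries C4, so the ring fusion is cis and the C10 hydrogen is β (tether control). The C9 palladium enolate has no syn β-hydrogen (H10 is anti), so formate replaces iodide, loses CO2, and the palladium hydride reductively eliminates to C9–H and returns zerovalent palladium. The closest known reaction type is the palladium-catalysed asymmetric reductive Heck desymmetrisation of 4,4-disubstituted cyclohexadienones with tethered aryl halides; alkenyl iodides are the less common partners. The quaternary centre C5 is fixed by which diastereotopic double bond inserts: the chiral bisphosphine differentiates the two arms, and the C4 methyl and C3 silyloxy groups add a substrate bias because they can both sit pseudo-equatorially in a given half-chair of the forming ring for one arm only. The step needs arm selection and insertion ahead of hydride transfer; the planar dienone and the short Z tether allow only the 6-exo mode, and any dienone formed by β-hydride elimination after enolate epimerisation is 17, the next intermediate.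

Step 11
Reactants: 16 (4aS,5R,6R,8aS)-6-[(tert-butyldimethylsilyl)oxy]-4a,5-dimethyl-4a,5,6,8a-tetrahydronaphthalen-2(1H)-one
Product: 17 (4aR,5R,6R)-6-[(tert-butyldimethylsilyl)oxy]-4a,5-dimethyl-5,6-dihydronaphthalen-2(4aH)-one (1,6,9-trien-8-one in target numbering)
Conditions: IBX, PhMe/DMSO (2:1), 75 °C
Reagents that add atoms: none
Why: Second IBX dehydrogenation: C9 is the only enolisable position of enone 16, so the new double bond can only be C9=C10, conjugated onward to C1=C2; the sacrificial C10 centre is erased and C5 is untouched.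

Step 12
Reactants: 17 (4aR,5R,6R)-6-[(tert-butyldimethylsilyl)oxy]-4a,5-dimethyl-5,6-dihydronaphthalen-2(4aH)-one
Product: 18 (4aR,5R,6R)-6-[(tert-butyldimethylsilyl)oxy]-4a,5-dimethyl-4,4a,5,6,7,8-hexahydronaphthalen-2(3H)-one (9-en-8-one in target numbering)
Conditions: H2 (1 atm), RhCl(PPh3)3 (10 mol %), PhH, rt
Reagents that add atoms: none
Why: Homogeneous hydrogenation with RhCl(PPh3)3 discriminates by substitution: the disubstituted C6=C7 and C1=C2 bonds are reduced while the trisubstituted, β,β-disubstituted enone bond C9=C10 is left, the pattern known from the selective reduction of cross-conjugated and linear steroidal dienones to 4-en-3-ones.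

Step 13
Reactants: 18 (4aR,5R,6R)-6-[(tert-butyldimethylsilyl)oxy]-4a,5-dimethyl-4,4a,5,6,7,8-hexahydronaphthalen-2(3H)-one; 19 acetone
Product: 21 (3S,4aR,5R,6R)-6-[(tert-butyldimethylsilyl)oxy]-3-(2-hydroxypropan-2-yl)-4a,5-dimethyl-4,4a,5,6,7,8-hexahydronaphthalen-2(3H)-one, via lithium dienolate 20 (not isolated)
Conditions: LiN(i-Pr)2, THF, −78 °C; then 19, −78 °C; AcOH, −78 °C
Reagents that add atoms: none
Why: Kinetic deprotonation of the enone takes the α′ hydrogen at C7 (the γ position C1 is not touched at −78 °C), and dienolate 20 undergoes aldol addition to acetone from the α face, opposite the pseudo-axial angular methyl C14, giving the equatorial 7α side chain; the cold acid quench prevents retro-aldol.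

Step 14
Reactants: 21 (3S,4aR,5R,6R)-6-[(tert-butyldimethylsilyl)oxy]-3-(2-hydroxypropan-2-yl)-4a,5-dimethyl-4,4a,5,6,7,8-hexahydronaphthalen-2(3H)-one
Product: 23 trans-fused bis(trimethylsilyl) compound: 3α-(tert-butyldimethylsilyloxy)-4β,5β-dimethyl-8-(trimethylsilyloxy)-7α-[2-(trimethylsilyloxy)propan-2-yl]-10α-H-octal-8(9)-ene (target numbering), via dilithium enolate alkoxide 22 (not isolated)
Conditions: Li, NH3(l)/THF, −78 °C; isoprene; NH3 removed; Me3SiCl, Et3N, THF, −78 → 0 °C
Reagents that add atoms: chlorotrimethylsilane, C[Si](C)(C)Cl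
Why: Dissolving-metal (Birch-type) enone reduction: the C10 carbanion is protonated on its axial α face by the substrate's own tertiary hydroxyl, which gives the trans ring fusion, and the regiodefined C8–C9 enolate and the alkoxide of 22 are both silylated; once C8 is an enolate carbon the aldolate cannot fragment.

Step 15
Reactants: 23 trans-fused bis(trimethylsilyl) compound (8-silyl enol ether, 11-silyl ether)
Product: 25 (1S,3S,4aR,5R,6R,8aR)-6-[(tert-butyldimethylsilyl)oxy]-1-hydroxy-3-(2-hydroxypropan-2-yl)-4a,5-dimethyloctahydronaphthalen-2(1H)-one, via 9α-silyloxy ketone 24 (not isolated)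
Conditions: 3-chloroperbenzoic acid, NaHCO3, CH2Cl2, −20 → 0 °C; then citric acid, MeOH, rt
Reagents that add atoms: 3-chloroperbenzoic acid, O=C(OO)c1cccc(Cl)c1
Why: Rubottom oxidation: the peracid epoxidises the electron-rich silyl enol ether from the α face, away from the syn-axial C14 methyl, silyl migration gives the 9α-silyloxy ketone 24, and mild acid methanolysis removes both trimethylsilyl groups but not the tert-butyldimethylsilyl ether; 9α is also the equatorial, preferred position.

Step 16
Reactants: 25 (1S,3S,4aR,5R,6R,8aR)-6-[(tert-butyldimethylsilyl)oxy]-1-hydroxy-3-(2-hydroxypropan-2-yl)-4a,5-dimethyloctahydronaphthalen-2(1H)-one; 26 (2E)-3-methylpent-2-enoic acid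
Product: 27 (1S,3S,4aR,5R,6R,8aR)-6-[(tert-butyldimethylsilyl)oxy]-3-(2-hydroxypropan-2-yl)-4a,5-dimethyl-2-oxodecahydronaphthalen-1-yl (2E)-3-methylpent-2-enoate
Conditions: N,N'-dicyclohexylcarbodiimide, DMAP (cat.), CH2Cl2, 0 °C → rt
Reagents that add atoms: none
Why: Steglich esterification acylates the secondary C9 hydroxyl only; the tertiary C11 hydroxyl does not react and C3 is still silylated, which is how the two ester sites are told apart.

Step 17
Reactants: 27 (1S,3S,4aR,5R,6R,8aR)-6-[(tert-butyldimethylsilyl)oxy]-3-(2-hydroxypropan-2-yl)-4a,5-dimethyl-2-oxodecahydronaphthalen-1-yl (2E)-3-methylpent-2-enoate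
Product: 28 (1S,3S,4aR,5R,6R,8aR)-6-hydroxy-3-(2-hydroxypropan-2-yl)-4a,5-dimethyl-2-oxodecahydronaphthalen-1-yl (2E)-3-methylpent-2-enoate
Conditions: HF·pyridine, pyridine/THF, 0 °C → rt
Reagents that add atoms: none
Why: Fluoride-mediated desilylation under buffered, non-basic conditions frees the C3 hydroxyl, so the α-acyloxy ketone should neither epimerise nor undergo acyl shift.

Step 18
Reactants: 28 (1S,3S,4aR,5R,6R,8aR)-6-hydroxy-3-(2-hydroxypropan-2-yl)-4a,5-dimethyl-2-oxodecahydronaphthalen-1-yl (2E)-3-methylpent-2-enoate; 29 (2Z)-2-methylbut-2-enoic acid (angelic acid)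
Product: 31 (1S,3S,4aR,5R,6R,8aR)-3-(2-hydroxypropan-2-yl)-4a,5-dimethyl-6-{[(2Z)-2-methylbut-2-enoyl]oxy}-2-oxodecahydronaphthalen-1-yl (2E)-3-methylpent-2-enoate, via mixed anhydride 30 (not isolated)
Conditions: 29, 2,4,6-Cl3C6H2COCl, Et3N, PhMe, rt; then 28, 75 °C
Reagents that add atoms: none
Why: Yamaguchi-type esterification through mixed anhydride 30 transfers the angeloyl group to the equatorial C3 hydroxyl without a nucleophilic catalyst, conditions under which the Z geometry of angelates is retained; the tertiary hydroxyl stays free.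

Step 19
Reactants: 31 (1S,3S,4aR,5R,6R,8aR)-3-(2-hydroxypropan-2-yl)-4a,5-dimethyl-6-{[(2Z)-2-methylbut-2-enoyl]oxy}-2-oxodecahydronaphthalen-1-yl (2E)-3-methylpent-2-enoate
Product: 32 (1S,3S,4aR,5R,6R,8aR)-4a,5-dimethyl-6-{[(2Z)-2-methylbut-2-enoyl]oxy}-2-oxo-3-(prop-1-en-2-yl)decahydronaphthalen-1-yl (2E)-3-methylpent-2-enoate (target)
Conditions: methyl N-(triethylammoniosulfonyl)carbamate (Burgess reagent), PhH, rt → 50 °C
Reagents that add atoms: none
Why: Burgess dehydration by syn elimination of the tertiary sulfamate: reaching a methyl hydrogen needs only rotation about C11–CH3, whereas reaching the axial C7 hydrogen forces both methyls to eclipse ring bonds beneath the syn-axial C14 methyl, so the 11,12-alkene is expected; the neutral medium protects the β,γ-unsaturated ketone, the α-acyloxy ketone and the angelate.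

## Compound list

1 | ethyl (2Z)-3-iodoprop-2-enoate | CCOC(=O)/C=C\I | starting material
2 | (2Z)-3-iodoprop-2-enal | O=C/C=C\I | intermediate
3 | (4S)-4-benzyl-3-propanoyl-1,3-oxazolidin-2-one | CCC(=O)N1[C@@H](Cc2ccccc2)COC1=O | starting material
4 | (4S)-4-benzyl-3-[(1Z)-1-(dibutylboranyloxy)prop-1-en-1-yl]-1,3-oxazolidin-2-one (boron enolate of 3) | C/C=C(\OB(CCCC)CCCC)N1[C@@H](Cc2ccccc2)COC1=O | intermediate
5 | (4S)-4-benzyl-3-[(2S,3S,4Z)-3-hydroxy-5-iodo-2-methylpent-4-enoyl]-1,3-oxazolidin-2-one | O=C([C@@H](C)[C@H](O)/C=C\I)N1[C@@H](Cc2ccccc2)COC1=O | intermediate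
6 | (2S,3S,4Z)-3-hydroxy-5-iodo-N-methoxy-N,2-dimethylpent-4-enamide | CON(C)C(=O)[C@@H](C)[C@H](O)/C=C\I | intermediate
7 | (2S,3S,4Z)-3-[(tert-butyldimethylsilyl)oxy]-5-iodo-N-methoxy-N,2-dimethylpent-4-enamide | CON(C)C(=O)[C@@H](C)[C@H](O[Si](C)(C)C(C)(C)C)/C=C\I | intermediate
8 | (3S,4S,5Z)-4-[(tert-butyldimethylsilyl)oxy]-6-iodo-3-methylhex-5-en-2-one | CC(=O)[C@@H](C)[C@H](O[Si](C)(C)C(C)(C)C)/C=C\I | intermediate
9 | (3R,4S,5Z)-4-[(tert-butyldimethylsilyl)oxy]-6-iodo-1-methoxy-2,3-dimethylhexa-1,5-diene (1E/1Z mixture) | COC=C(C)[C@@H](C)[C@H](O[Si](C)(C)C(C)(C)C)/C=C\I | intermediate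
10 | (3R,4S,5Z)-4-[(tert-butyldimethylsilyl)oxy]-6-iodo-2,3-dimethylhex-5-enal (both C2 epimers) | O=CC(C)[C@@H](C)[C@H](O[Si](C)(C)C(C)(C)C)/C=C\I | intermediate
11 | but-3-en-2-one (methyl vinyl ketone) | CC(=O)C=C | starting material
12 | 1-[(3R,4S,5Z)-4-[(tert-butyldimethylsilyl)oxy]-6-iodo-2,3-dimethylhexa-1,5-dien-1-yl]pyrrolidine | C(=C(C)[C@@H](C)[C@H](O[Si](C)(C)C(C)(C)C)/C=C\I)N1CCCC1 | intermediate
13 | 2-methyl-2-[(2R,3S,4Z)-3-[(tert-butyldimethylsilyl)oxy]-5-iodopent-4-en-2-yl]-5-oxohexanal (both C2 epimers) | CC(=O)CCC(C)(C=O)[C@@H](C)[C@H](O[Si](C)(C)C(C)(C)C)/C=C\I | intermediate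
14 | 4-methyl-4-[(2R,3S,4Z)-3-[(tert-butyldimethylsilyl)oxy]-5-iodopent-4-en-2-yl]cyclohex-2-en-1-one (both C4 epimers) | CC1([C@@H](C)[C@H](O[Si](C)(C)C(C)(C)C)/C=C\I)C=CC(=O)CC1 | intermediate
15 | 4-methyl-4-[(2R,3S,4Z)-3-[(tert-butyldimethylsilyl)oxy]-5-iodopent-4-en-2-yl]cyclohexa-2,5-dien-1-one | CC1([C@@H](C)[C@H](O[Si](C)(C)C(C)(C)C)/C=C\I)C=CC(=O)C=C1 | intermediate
16 | (4aS,5R,6R,8aS)-6-[(tert-butyldimethylsilyl)oxy]-4a,5-dimethyl-4a,5,6,8a-tetrahydronaphthalen-2(1H)-one | O=C1C=C[C@]2(C)[C@@H](C)[C@H](O[Si](C)(C)C(C)(C)C)C=C[C@@H]2C1 | intermediate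
17 | (4aR,5R,6R)-6-[(tert-butyldimethylsilyl)oxy]-4a,5-dimethyl-5,6-dihydronaphthalen-2(4aH)-one | O=C1C=C[C@]2(C)[C@@H](C)[C@H](O[Si](C)(C)C(C)(C)C)C=CC2=C1 | intermediate
18 | (4aR,5R,6R)-6-[(tert-butyldimethylsilyl)oxy]-4a,5-dimethyl-4,4a,5,6,7,8-hexahydronaphthalen-2(3H)-one | O=C1CC[C@]2(C)[C@@H](C)[C@H](O[Si](C)(C)C(C)(C)C)CCC2=C1 | intermediate
19 | acetone | CC(C)=O | starting material
20 | lithium cross-conjugated dienolate of 18 (O–C8=C7 and C9=C10 in target numbering) | [Li]OC1=CC[C@]2(C)[C@@H](C)[C@H](O[Si](C)(C)C(C)(C)C)CCC2=C1 | intermediate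
21 | (3S,4aR,5R,6R)-6-[(tert-butyldimethylsilyl)oxy]-3-(2-hydroxypropan-2-yl)-4a,5-dimethyl-4,4a,5,6,7,8-hexahydronaphthalen-2(3H)-one | CC(C)(O)[C@@H]1C[C@]2(C)[C@@H](C)[C@H](O[Si](C)(C)C(C)(C)C)CCC2=CC1=O | intermediate
22 | dilithium C8-enolate C11-alkoxide of the trans-fused reduction product (10α-H) | CC(C)(O[Li])[C@@H]1C[C@]2(C)[C@@H](C)[C@H](O[Si](C)(C)C(C)(C)C)CC[C@H]2C=C1O[Li] | intermediate
23 | trans-fused 3α-(tert-butyldimethylsilyloxy)-4β,5β-dimethyl-8-(trimethylsilyloxy)-7α-[2-(trimethylsilyloxy)propan-2-yl]-10α-H-octal-8(9)-ene (target numbering) | CC(C)(O[Si](C)(C)C)[C@@H]1C[C@]2(C)[C@@H](C)[C@H](O[Si](C)(C)C(C)(C)C)CC[C@H]2C=C1O[Si](C)(C)C | intermediate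
24 | trans-fused 3α-(tert-butyldimethylsilyloxy)-9α-(trimethylsilyloxy)-7α-[2-(trimethylsilyloxy)propan-2-yl]-4β,5β-dimethyldecalin-8-one (target numbering) | CC(C)(O[Si](C)(C)C)[C@@H]1C[C@]2(C)[C@@H](C)[C@H](O[Si](C)(C)C(C)(C)C)CC[C@H]2[C@H](O[Si](C)(C)C)C1=O | intermediate
25 | (1S,3S,4aR,5R,6R,8aR)-6-[(tert-butyldimethylsilyl)oxy]-1-hydroxy-3-(2-hydroxypropan-2-yl)-4a,5-dimethyloctahydronaphthalen-2(1H)-one | CC(C)(O)[C@@H]1C[C@]2(C)[C@@H](C)[C@H](O[Si](C)(C)C(C)(C)C)CC[C@H]2[C@H](O)C1=O | intermediate
26 | (2E)-3-methylpent-2-enoic acid | CC/C(C)=C/C(=O)O | starting material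
27 | (1S,3S,4aR,5R,6R,8aR)-6-[(tert-butyldimethylsilyl)oxy]-3-(2-hydroxypropan-2-yl)-4a,5-dimethyl-2-oxodecahydronaphthalen-1-yl (2E)-3-methylpent-2-enoate | CC(C)(O)[C@@H]1C[C@]2(C)[C@@H](C)[C@H](O[Si](C)(C)C(C)(C)C)CC[C@H]2[C@H](OC(=O)/C=C(\C)CC)C1=O | intermediate
28 | (1S,3S,4aR,5R,6R,8aR)-6-hydroxy-3-(2-hydroxypropan-2-yl)-4a,5-dimethyl-2-oxodecahydronaphthalen-1-yl (2E)-3-methylpent-2-enoate | CC(C)(O)[C@@H]1C[C@]2(C)[C@@H](C)[C@H](O)CC[C@H]2[C@H](OC(=O)/C=C(\C)CC)C1=O | intermediate
29 | (2Z)-2-methylbut-2-enoic acid (angelic acid) | C/C=C(/C)C(=O)O | starting material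
30 | (2Z)-2-methylbut-2-enoic 2,4,6-trichlorobenzoic anhydride | C/C=C(/C)C(=O)OC(=O)c1c(Cl)cc(Cl)cc1Cl | intermediate
31 | (1S,3S,4aR,5R,6R,8aR)-3-(2-hydroxypropan-2-yl)-4a,5-dimethyl-6-{[(2Z)-2-methylbut-2-enoyl]oxy}-2-oxodecahydronaphthalen-1-yl (2E)-3-methylpent-2-enoate | CC(C)(O)[C@@H]1C[C@]2(C)[C@@H](C)[C@H](OC(=O)/C(C)=C\C)CC[C@H]2[C@H](OC(=O)/C=C(\C)CC)C1=O | intermediate
32 | (1S,3S,4aR,5R,6R,8aR)-4a,5-dimethyl-6-{[(2Z)-2-methylbut-2-enoyl]oxy}-2-oxo-3-(prop-1-en-2-yl)decahydronaphthalen-1-yl (2E)-3-methylpent-2-enoate | C=C(C)[C@@H]1C[C@]2(C)[C@@H](C)[C@H](OC(=O)/C(C)=C\C)CC[C@H]2[C@H](OC(=O)/C=C(\C)CC)C1=O | target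

## Step count and least certain steps

Total: 19 steps. Longest linear sequence: 19 steps (1 → 32); compounds 3, 11, 19, 26 and 29 enter as bought materials.

**Step 10 (key step).**
- What may go wrong: poor discrimination between the two enone arms. The sense of catalyst control for an alkenyl tether carrying two stereocentres is not secured by analogy, so the ligand enantiomer is chosen by trial; its bias and that of the C4/C3 substituents may oppose each other. The alkenylpalladium may also be reduced by formate before it inserts (loss of iodine without ring closure), and the iodide-bound catalyst may lose selectivity.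
- Fallback: from 15, a tin-hydride-mediated radical cyclisation (Bu3SnH added slowly, AIBN, PhH, 80 °C). The alkenyl radical adds 6-exo to one enone arm and comes back to the route at 16. It passes through no new isolable compound (F0). Arm selection then rests on the C4 and C3 substituents alone; the other C5 epimer would be removed by chromatography.

**Step 19.**
- What may go wrong: elimination toward C7 instead of toward a methyl group, driven by the acidity of the hydrogen α to the ketone, giving the conjugated isopropylidene ketone; or ionisation of the tertiary sulfamate followed by unselective proton loss.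
- Fallback: take the carbonyl out of play for the elimination. From 31, reduce the ketone at −78 °C (NaBH4, CeCl3·7H2O, MeOH, cold buffered quench to avoid acyl shift) to the C8 alcohol F1. Silylate the secondary hydroxyl (Et3SiCl, imidazole) to the C8 triethylsilyl ether F2. Dehydrate the tertiary alcohol, where only sterics and statistics now decide, to the isopropenyl silyl ether F3. Remove the silyl group (HF·pyridine) to the isopropenyl C8 alcohol F4. Oxidise with Dess–Martin periodinane to return at 32.

**Step 12.**
- What may go wrong: stalling at the C1=C2 bond beside the bulky silyloxy group, or slow over-reduction of C9=C10.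
- Fallback: from 16, hydrogenate both disubstituted alkenes over Pd/C to the saturated cis-fused ketone F5. Form the silyl enol ether under equilibrating conditions (Me3SiCl, NaI, Et3N, MeCN), which for cis-fused ketones of this type favours the double bond toward the ring fusion, giving the C8–C9 trimethylsilyl enol ether F6. Oxidise with Pd(OAc)2 in MeCN (Saegusa–Ito) to return at 18.

**Step 8.**
- What may go wrong: slow Michael addition at the hindered α-carbon (a quaternary centre is formed next to the branched C4), polymerisation of 11, or partial loss of the silyl ether during the buffered cyclisation.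
- Fallback: change the nucleophile and its activation. From 10, form the trimethylsilyl enol ether F7 (Me3SiCl, NaI, Et3N, MeCN). Carry out a Mukaiyama–Michael addition to 11 (catalytic Me3SiOTf, CH2Cl2, −78 °C), which gives keto aldehyde 13 after work-up. Cyclise with pyrrolidinium acetate to return at 14.

**Step 6.**
- What may go wrong: enolisation of the ketone by the basic ylide, which would erode the C4 configuration, and base-induced loss of HI from the Z-iodoalkene.
- Fallback: a non-basic methylenation followed by hydroboration. From 8, Zn, CH2Br2, TiCl4 (Takai–Lombardo) gives the 1,1-disubstituted alkene F8. 9-BBN then NaBO3 gives the primary alcohol F9; the borane should prefer the 1,1-disubstituted alkene over the iodoalkene. Dess–Martin oxidation returns at 10.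

## Further compounds

F0 | step 10 | none | none
F1 | step 19 | C8 alcohol of 31 (either C8 epimer; 7α-(2-hydroxypropan-2-yl), both esters in place) | CC(C)(O)[C@@H]1C[C@]2(C)[C@@H](C)[C@H](OC(=O)/C(C)=C\C)CC[C@H]2[C@H](OC(=O)/C=C(\C)CC)C1O
F2 | step 19 | C8 triethylsilyl ether of F1 | CC(C)(O)[C@@H]1C[C@]2(C)[C@@H](C)[C@H](OC(=O)/C(C)=C\C)CC[C@H]2[C@H](OC(=O)/C=C(\C)CC)C1O[Si](CC)(CC)CC
F3 | step 19 | 7α-isopropenyl C8 triethylsilyl ether | C=C(C)[C@@H]1C[C@]2(C)[C@@H](C)[C@H](OC(=O)/C(C)=C\C)CC[C@H]2[C@H](OC(=O)/C=C(\C)CC)C1O[Si](CC)(CC)CC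
F4 | step 19 | 7α-isopropenyl C8 alcohol (8-dihydro form of 32) | C=C(C)[C@@H]1C[C@]2(C)[C@@H](C)[C@H](OC(=O)/C(C)=C\C)CC[C@H]2[C@H](OC(=O)/C=C(\C)CC)C1O
F5 | step 12 | cis-fused saturated ketone: 3α-(tert-butyldimethylsilyloxy)-4β,5β-dimethyl-10β-H-decalin-8-one (target numbering) | O=C1CC[C@]2(C)[C@@H](C)[C@H](O[Si](C)(C)C(C)(C)C)CC[C@@H]2C1
F6 | step 12 | C8–C9 trimethylsilyl enol ether of F5 | C[Si](C)(C)OC=1CC[C@]2(C)[C@@H](C)[C@H](O[Si](C)(C)C(C)(C)C)CC[C@@H]2C=1
F7 | step 8 | trimethylsilyl enol ether of 10: (3R,4S,5Z)-4-[(tert-butyldimethylsilyl)oxy]-6-iodo-2,3-dimethyl-1-(trimethylsilyloxy)hexa-1,5-diene | C[Si](C)(C)OC=C(C)[C@@H](C)[C@H](O[Si](C)(C)C(C)(C)C)/C=C\I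
F8 | step 6 | (3R,4S,5Z)-4-[(tert-butyldimethylsilyl)oxy]-6-iodo-2,3-dimethylhexa-1,5-diene | C=C(C)[C@@H](C)[C@H](O[Si](C)(C)C(C)(C)C)/C=C\I
F9 | step 6 | (3R,4S,5Z)-4-[(tert-butyldimethylsilyl)oxy]-6-iodo-2,3-dimethylhex-5-en-1-ol (both C2 epimers) | OCC(C)[C@@H](C)[C@H](O[Si](C)(C)C(C)(C)C)/C=C\I
A1 | alternative 1 | 9α-hydroxy-8β-(4-methoxybenzyloxy)-4β,5β-dimethyl-trans-decalin-3-one (target numbering) | C1C[C@]2(C)[C@@H](C)C(=O)CC[C@H]2[C@H](O)[C@H]1OCc3ccc(OC)cc3
A2 | alternative 2 | 6-hydroxy-8-oxo trans-decalin with the C9 (2E)-3-methylpent-2-enoate and the C3 tert-butyldimethylsilyl ether | C1[C@H](O)[C@]2(C)[C@@H](C)[C@H](O[Si](C)(C)C(C)(C)C)CC[C@H]2[C@H](OC(=O)/C=C(\C)CC)C1=O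
A3 | alternative 3 | cis-fused 9,9-dimethoxy-4β,5β-dimethyl-3-(tert-butyldimethylsilyloxy)-2,6-dien-8-one (target numbering) | C1=C[C@]2(C)[C@@H](C)C(O[Si](C)(C)C(C)(C)C)=CC[C@@H]2C(OC)(OC)C1=O
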